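## Structural features

Schizotenuin A is a 2-arylbenzofuran in which the benzo ring (ring A) is fused to the furan (ring B), and C2 of the furan carries a 3,4-dihydroxyphenyl group (ring C). C3 bears a carboxyl group esterified with the secondary hydroxyl of (R)-3-(3,4-dihydroxyphenyl)lactic acid (danshensu). C5 bears an (E)-propenoate esterified with a second (R)-danshensu unit, and C7 bears a free hydroxyl. The only stereocentres are the two lactate α-carbons, both R and far apart. Each sits between a carboxyl and an acyloxy group, so base can epimerise it or eliminate the acyloxy group. Fragile elements are the three catechols and the C7 phenol (air oxidation), the two secondary acyl–oxygen linkages, and the E alkene, which rules out hydrogenolysis and short-wavelength light late in the route. The real difficulty is the fully substituted furan, whose C3 ester is flanked by the C2 aryl group and the peri C4–H and is therefore hard to make by acylation with a crowded acid. Added to this are the meta relationship of the C5 carbon substituent and the C7 oxygen on ring A, and the release of seven phenols and two acids at the end. The key step uses the fact that the sequence O1–C2(aryl)–C3, with the carboxyl carbon on C3 and C3a as its other neighbour, is a flavanone pyranone ring whose C4 carbonyl carbon has been pushed out of the ring. A Wolff ring contraction of a 3-diazoflavanone therefore gives the five-membered ring and delivers the ester carbon as a ketene.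

## Logic of the disconnections

16 from 15: the nine O–benzyl bonds (seven aryl ethers, two esters) are cut. One protecting group for every acidic OH keeps the end to a single operation that needs no hydrogen, so the alkene is safe. The forward step must cleave benzyl–oxygen bonds with a Lewis acid while sparing three acyl–oxygen bonds and the cinnamate.

15 from 13 and 14: the bond between C5 of ring A and the β-carbon of the propenoate is cut. This removes the second danshensu unit as a ready-made acrylate and leaves an aryl bromide; the E geometry follows from syn insertion and syn β-hydride elimination. The forward step needs oxidative addition into an electron-rich bromide under base mild enough for the α-acyloxy ester centres.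

14 from 10: the acyl–oxygen bond of the acrylate is cut, so both ester partners of the target come from one protected alcohol. The demand is only a clean O-acylation without touching the α-centre.

13 from 12: the C2=C3 double bond is retrosynthetically saturated. This exposes an sp3 C3, which is what the ring-contraction retron needs, at the cost of one later dehydrogenation. The forward step must abstract hydride at C2 (benzylic and α to oxygen) in preference to the other benzylic positions.

12 from 8 and 10, through 11: the C3–C3a bond and the ester C–O bond are cut, and C3a is reconnected to the carboxyl carbon, which becomes the ring ketone. This turns a crowded tetrasubstituted furan ester into a flavanone and an alcohol. The forward step must make the aryl carbon migrate rather than the C2 hydrogen, and the ketene must be captured by a hindered secondary alcohol.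

10 from 9: three O–benzyl bonds are cut, back to the commercial sodium salt of the natural acid. The forward alkylation must leave the secondary hydroxyl free.

8 from 6, through 7: the C3=N2 bond is cut. The forward step must activate C3 of a ketone whose enolate can open the ring by β-elimination, so it has to run cold and fast.

6 from 3 and 4, through 5: O1–C2 (oxa-Michael) and C2–C3 (aldol condensation) are cut. The whole C6–C3–C6 skeleton then comes from an acetophenone and an aldehyde. The demand is a chalcone–flavanone equilibrium that can be driven or recycled.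

3 from 2 from 1: the C–Br bond and the 3'-O–benzyl bond are cut. The bromine goes para to the free phenol, which becomes C5 of the benzofuran; the forward benzylation must distinguish the two adjacent hydroxyls.

## Other disconnections considered

Alternative 1: Ring A is disconnected at C4–C5, C6–C7 and C7–C7a, leaving a fully substituted furan. In the forward sense the furyl diazomethyl ketone A1 would be irradiated with the siloxyalkyne A2. Wolff rearrangement gives a furyl ketene, [2+2] addition to A2 gives a cyclobutenone, 4π opening and 6π closure onto the furan C5 followed by tautomerisation should give the 7-hydroxy-5-siloxybenzofuran A3. In its favour, the benzofuran is aromatic from the start, so no dehydrogenation is needed and there is no competing hydride shift; on both points it is better than the chosen plan. The meta oxygen pattern is also fixed by the mechanism, and the two oxygens come out differentiated. Against it, A1 requires a 2-aryl furan with two different carbonyl groups at C3 and C4 and a diazomethyl ketone made in the presence of the danshensu ester. The electrocyclic closure needs heating after the photolysis, and C5 arrives as oxygen, not carbon. A3 would therefore need protection of the C7 phenol, desilylation, triflation and only then the coupling with 14. Both plans rest on a photochemical Wolff rearrangement and a ketene, so they are equal in mechanistic risk at that stage. Overall the alternative is clearly longer and has a harder precursor.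

Alternative 2: The two bonds that join the two caffeoyl halves, C3–C3a and O1–C2, are cut, so the target becomes a dimer of the protected rosmarinate A4. Oxidation of A4 with Ag2O would give phenoxyl radicals, coupling of the side-chain β-carbon of one to the ring carbon ortho to the phenol of the other, and closure of the quinone methide by the phenol oxygen to the trans dihydrofuran A5. In its favour, the whole skeleton with both danshensu esters and the E-propenoate is assembled in one step from a single monomer without halide or palladium; on step economy and convergence it is better than the chosen plan. Against it, regiocontrol among the possible radical coupling modes is uncertain, only part of the monomer can end up as the wanted dimer, and the absolute configuration at C2 and C3 is uncontrolled (harmless, since both centres are later flattened). The free phenol on ring C would also be exposed to the quinone oxidant in the aromatisation that is still needed. On the need for a dehydrogenation and a Lewis-acid deprotection the two plans are equal. The chosen plan is longer but each of its bonds is formed at a predetermined position.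

Alternative 3: O1–C2, the C3–carboxyl bond and the ester C–O bond are cut, giving the o-alkynylphenol A6, carbon monoxide A7 and alcohol 10. With Pd(O2CCF3)2 and a quinone as terminal oxidant, anti oxypalladation of the alkyne by the phenol, insertion of A7 and alcoholysis of the acyl–palladium by 10 should give A8, which is the same compound as 15. In its favour, the furan is formed aromatic and the side chain is already in place, so the product of the key step is the penultimate compound. On oxidation-level economy and probably on step count it is better than the chosen plan. It is equal in making the crowded ester from a one-carbon electrophile and the alcohol and not from a hindered acid. Against it, this carbonylation is normally run with a simple alcohol as solvent. With 10 as a stoichiometric, hindered nucleophile, protodepalladation to the C3–H benzofuran and non-carbonylative cyclisation should compete, and the acrylate in A6 offers the organopalladium intermediate a competing insertion partner. A6 may also cyclise prematurely while it is being made. The chosen plan has firmer precedent for the capture step (a ketene adds alcohols without a catalyst) but pays with a dehydrogenation and a separate coupling.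

Key step: step 6

Remarks on the chemistry: C2 of compounds 6–8 is racemic and 12 is a mixture at C2 and C3; both centres become sp2 in step 7, so no control is attempted. Flavanone C6 and C8 become benzofuran C5 and C7; the structures of the precursor and product of the key step were checked against this mapping and need no correction. The diazo group is introduced by detrifluoroacetylative diazo transfer in one operation instead of through an oxime and chloramine, and the photolysis uses 365 nm light so that the C–Br bond is not excited.

Step 1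
Reactants: 1 2',3'-dihydroxyacetophenone
Product: 2 1-[3-(benzyloxy)-2-hydroxyphenyl]ethan-1-one
Conditions: NaH (2.1 equiv), DMSO–THF, 15 °C; BnBr (1.0 equiv); dilute HCl quench
Reagents that add atoms: benzyl bromide, BrCc1ccccc1
Why: Regioselective Williamson etherification of the catecholate dianion: the 2'-phenoxide is conjugated with and chelated to the acetyl group, so the 3'-phenoxide is the more nucleophilic oxygen and takes the single equivalent of benzyl bromide.

Step 2
Reactants: 2 1-[3-(benzyloxy)-2-hydroxyphenyl]ethan-1-one
Product: 3 1-[3-(benzyloxy)-5-bromo-2-hydroxyphenyl]ethan-1-one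
Conditions: NBS (1.05 equiv), MeCN, 0 °C → 20 °C
Reagents that add atoms: N-bromosuccinimide, O=C1CCC(=O)N1Br
Why: Electrophilic aromatic bromination directed by the free phenol; both ortho positions are occupied, so bromine should enter para to the hydroxyl, which is also meta to the acetyl group.

Step 3
Reactants: 3 1-[3-(benzyloxy)-5-bromo-2-hydroxyphenyl]ethan-1-one; 4 3,4-bis(benzyloxy)benzaldehyde
Product: 6 racemic 8-(benzyloxy)-2-[3,4-bis(benzyloxy)phenyl]-6-bromochroman-4-one, via 2'-hydroxychalcone 5 (not isolated)
Conditions: KOH (aq. 50%), EtOH–THF, 20 °C; then AcOH to pH 6–7, reflux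
Reagents that add atoms: none
Why: Claisen–Schmidt condensation gives the E-chalcone, and in the acetate buffer formed on neutralisation the 2'-phenol should add to the enone (6-endo-trig oxa-Michael) to give the flavanone. The cyclisation is an equilibrium, so unreacted 5 can be recovered and resubmitted; C2 is formed racemic and is erased later.

Step 4
Reactants: 6 racemic 8-(benzyloxy)-2-[3,4-bis(benzyloxy)phenyl]-6-bromochroman-4-one
Product: 8 racemic 8-(benzyloxy)-2-[3,4-bis(benzyloxy)phenyl]-6-bromo-3-diazochroman-4-one, via 3-(trifluoroacetyl)flavanone 7 (not isolated)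
Conditions: LiHMDS (1.1 equiv), THF, −78 °C; CF3CO2CH2CF3 (1.2 equiv), −78 °C; dilute HCl quench, extraction, crude; p-ABSA (1.5 equiv), Et3N (1.5 equiv), H2O (1 equiv), MeCN, 20 °C
Reagents that add atoms: 2,2,2-trifluoroethyl trifluoroacetate, O=C(OCC(F)(F)F)C(F)(F)F (trifluoroacetyl group of 7, lost again); 4-acetamidobenzenesulfonyl azide, CC(=O)Nc1ccc(cc1)S(=O)(=O)N=[N+]=[N-] (the two nitrogen atoms of 8)
Why: Detrifluoroacetylative (Regitz-type) diazo transfer, established for cyclic aryl ketones: the lithium enolate is C-acylated at −78 °C faster than it can open the ring, and the resulting 1,3-dicarbonyl compound takes the diazo group from the sulfonyl azide with loss of the trifluoroacetyl group. C3 is the only enolisable position, so regiochemistry is not an issue.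

Step 5
Reactants: 9 sodium (R)-3-(3,4-dihydroxyphenyl)-2-hydroxypropanoate (danshensu sodium)
Product: 10 benzyl (R)-3-[3,4-bis(benzyloxy)phenyl]-2-hydroxypropanoate
Conditions: BnBr (3.3 equiv), K2CO3 (3 equiv), DMF, 20 °C, N2
Reagents that add atoms: benzyl bromide, BrCc1ccccc1
Why: Williamson etherification of the two phenoxides and SN2 esterification of the carboxylate; carbonate does not deprotonate the secondary alcohol, which stays free, and the α-centre is not enolised under these conditions.

Step 6
Reactants: 8 racemic 8-(benzyloxy)-2-[3,4-bis(benzyloxy)phenyl]-6-bromo-3-diazochroman-4-one; 10 benzyl (R)-3-[3,4-bis(benzyloxy)phenyl]-2-hydroxypropanoate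
Product: 12 benzyl (R)-3-[3,4-bis(benzyloxy)phenyl]-2-({7-(benzyloxy)-2-[3,4-bis(benzyloxy)phenyl]-5-bromo-2,3-dihydrobenzofuran-3-carbonyl}oxy)propanoate (mixture at C2 and C3), via benzofuran-3(2H)-ylidene ketene 11 (not isolated)
Conditions: hν (365 nm LEDs), 10 (1.5 equiv), PhMe (0.02 M), 15 °C, N2; then i-Pr2NEt (0.2 equiv), dark, 0 °C → 20 °C
Reagents that add atoms: none
Why: Wolff rearrangement: excitation of the diazo ketone expels N2 while aryl carbon C4a shifts from the carbonyl carbon C4 to C3, a concerted path that the ring favours because it holds C=O and C=N2 s-cis; the result is ketene 11, in which the former C4 is the exocyclic ketene carbon. The closest known reaction type is the photochemical ring contraction of 2-diazo-1-tetralones and 2-diazo-1-indanones to benzo-fused cycloalkanecarboxylates in alcohols, combined with the amine-promoted addition of lactate-type α-hydroxy esters to aryl alkyl ketenes. The dihydrofuran ring is closed by a 1,2-shift ring contraction (six-membered to five-membered, forming C3–C3a) and not by an end-to-end cyclisation, so no ring-closure rule applies. Alcohol 10 then adds across the ketene C=O and the enol tautomerises to the ester, which forms the hindered ester C–O bond without acyl activation; the C–O bond of 10 is not broken, so its R centre is retained. The new C3 centre is set by protonation of the ester enol, expected anti to the C2 aryl group and further biased by the chiral alkoxy group, but it needs no control because C2 and C3 are flattened in step 7. The step needs aryl migration to win over a 1,2-hydride shift from C2 (which would give the flavone) and over O–H insertion of a free carbene, and the locked s-cis geometry secures this; the C–Br bond is spared because the aryl bromide does not absorb at 365 nm, and complete ketene capture is secured by the excess of 10 and the amine added in the dark.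

Step 7
Reactants: 12 benzyl (R)-3-[3,4-bis(benzyloxy)phenyl]-2-({7-(benzyloxy)-2-[3,4-bis(benzyloxy)phenyl]-5-bromo-2,3-dihydrobenzofuran-3-carbonyl}oxy)propanoate
Product: 13 benzyl (R)-3-[3,4-bis(benzyloxy)phenyl]-2-({7-(benzyloxy)-2-[3,4-bis(benzyloxy)phenyl]-5-bromobenzofuran-3-carbonyl}oxy)propanoate
Conditions: DDQ (1.5 equiv), 1,4-dioxane, 90 °C, dark
Reagents that add atoms: none
Why: Quinone dehydrogenation: hydride abstraction at C2, which is benzylic to an electron-rich ring and α to O1, gives an oxocarbenium ion that loses the C3 proton to form the aromatic furan. Both diastereomers converge, and the neutral conditions leave the lactate centre alone.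

Step 8
Reactants: 10 benzyl (R)-3-[3,4-bis(benzyloxy)phenyl]-2-hydroxypropanoate
Product: 14 benzyl (R)-2-(acryloyloxy)-3-[3,4-bis(benzyloxy)phenyl]propanoate
Conditions: acryloyl chloride (1.2 equiv), Et3N (1.5 equiv), CH2Cl2, −20 → 0 °C
Reagents that add atoms: acryloyl chloride, C=CC(=O)Cl
Why: O-Acylation of a secondary alcohol with an acid chloride; the C–O bond at the stereocentre is not involved, so the R configuration is kept.

Step 9
Reactants: 13 benzyl (R)-3-[3,4-bis(benzyloxy)phenyl]-2-({7-(benzyloxy)-2-[3,4-bis(benzyloxy)phenyl]-5-bromobenzofuran-3-carbonyl}oxy)propanoate; 14 benzyl (R)-2-(acryloyloxy)-3-[3,4-bis(benzyloxy)phenyl]propanoate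
Product: 15 nonabenzyl schizotenuin A (seven benzyl ethers and two benzyl esters; E alkene; R,R)
Conditions: Pd2(dba)3 (2.5 mol%), [HP(t-Bu)3]BF4 (10 mol%), Cy2NMe (1.5 equiv), 14 (1.3 equiv), 1,4-dioxane, 50 °C
Reagents that add atoms: none
Why: Mizoroki–Heck reaction: oxidative addition of zerovalent palladium into the C5–Br bond, syn insertion of the acrylate and syn β-hydride elimination give the E-cinnamate. The bulky electron-rich phosphine allows a temperature and a hindered amine base that should not epimerise the α-acyloxy ester centres.

Step 10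
Reactants: 15 nonabenzyl schizotenuin A
Product: 16 schizotenuin A
Conditions: BCl3 (1 M in CH2Cl2, 20 equiv), C6HMe5 (30 equiv), CH2Cl2, −78 → −20 °C; MeOH quench
Reagents that add atoms: none
Why: Lewis-acid debenzylation with a non-basic cation scavenger: boron coordinates each benzylic oxygen, the benzyl cation is taken up by pentamethylbenzene by Friedel–Crafts alkylation, and the secondary acyl–oxygen bonds, which cannot ionise, should survive. No hydrogen or hydride is used, so the E alkene is untouched, and the product would be isolated by reversed-phase chromatography under inert gas.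

Compound list

1 | 2',3'-dihydroxyacetophenone | CC(=O)c1cccc(O)c1O | starting material
2 | 1-[3-(benzyloxy)-2-hydroxyphenyl]ethan-1-one | CC(=O)c1cccc(OCc2ccccc2)c1O | intermediate
3 | 1-[3-(benzyloxy)-5-bromo-2-hydroxyphenyl]ethan-1-one | CC(=O)c1cc(Br)cc(OCc2ccccc2)c1O | intermediate
4 | 3,4-bis(benzyloxy)benzaldehyde | O=Cc1ccc(OCc2ccccc2)c(OCc2ccccc2)c1 | starting material
5 | (E)-1-[3-(benzyloxy)-5-bromo-2-hydroxyphenyl]-3-[3,4-bis(benzyloxy)phenyl]prop-2-en-1-one | O=C(/C=C/c1ccc(OCc2ccccc2)c(OCc2ccccc2)c1)c1cc(Br)cc(OCc2ccccc2)c1O | intermediate (not isolated)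
6 | racemic 8-(benzyloxy)-2-[3,4-bis(benzyloxy)phenyl]-6-bromochroman-4-one | O=C1CC(c2ccc(OCc3ccccc3)c(OCc3ccccc3)c2)Oc2c(OCc3ccccc3)cc(Br)cc21 | intermediate
7 | racemic 8-(benzyloxy)-2-[3,4-bis(benzyloxy)phenyl]-6-bromo-3-(trifluoroacetyl)chroman-4-one (drawn as the diketone) | O=C1C(C(=O)C(F)(F)F)C(c2ccc(OCc3ccccc3)c(OCc3ccccc3)c2)Oc2c(OCc3ccccc3)cc(Br)cc21 | intermediate (not isolated)
8 | racemic 8-(benzyloxy)-2-[3,4-bis(benzyloxy)phenyl]-6-bromo-3-diazochroman-4-one | [N-]=[N+]=C1C(=O)c2cc(Br)cc(OCc3ccccc3)c2OC1c1ccc(OCc2ccccc2)c(OCc2ccccc2)c1 | intermediate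
9 | sodium (R)-3-(3,4-dihydroxyphenyl)-2-hydroxypropanoate | O[C@H](Cc1ccc(O)c(O)c1)C(=O)[O-].[Na+] | starting material
10 | benzyl (R)-3-[3,4-bis(benzyloxy)phenyl]-2-hydroxypropanoate | O[C@H](Cc1ccc(OCc2ccccc2)c(OCc2ccccc2)c1)C(=O)OCc1ccccc1 | intermediate
11 | racemic {7-(benzyloxy)-2-[3,4-bis(benzyloxy)phenyl]-5-bromobenzofuran-3(2H)-ylidene}methanone (ketene) | O=C=C1C(c2ccc(OCc3ccccc3)c(OCc3ccccc3)c2)Oc2c(OCc3ccccc3)cc(Br)cc21 | intermediate (not isolated)
12 | benzyl (R)-3-[3,4-bis(benzyloxy)phenyl]-2-({7-(benzyloxy)-2-[3,4-bis(benzyloxy)phenyl]-5-bromo-2,3-dihydrobenzofuran-3-carbonyl}oxy)propanoate, mixture at C2 and C3 | O=C(O[C@H](Cc1ccc(OCc2ccccc2)c(OCc2ccccc2)c1)C(=O)OCc1ccccc1)C1C(c2ccc(OCc3ccccc3)c(OCc3ccccc3)c2)Oc2c(OCc3ccccc3)cc(Br)cc21 | intermediate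
13 | benzyl (R)-3-[3,4-bis(benzyloxy)phenyl]-2-({7-(benzyloxy)-2-[3,4-bis(benzyloxy)phenyl]-5-bromobenzofuran-3-carbonyl}oxy)propanoate | O=C(O[C@H](Cc1ccc(OCc2ccccc2)c(OCc2ccccc2)c1)C(=O)OCc1ccccc1)c1c(-c2ccc(OCc3ccccc3)c(OCc3ccccc3)c2)oc2c(OCc3ccccc3)cc(Br)cc12 | intermediate
14 | benzyl (R)-2-(acryloyloxy)-3-[3,4-bis(benzyloxy)phenyl]propanoate | C=CC(=O)O[C@H](Cc1ccc(OCc2ccccc2)c(OCc2ccccc2)c1)C(=O)OCc1ccccc1 | intermediate
15 | nonabenzyl schizotenuin A | O=C(/C=C/c1cc(OCc2ccccc2)c2oc(-c3ccc(OCc4ccccc4)c(OCc4ccccc4)c3)c(C(=O)O[C@H](Cc3ccc(OCc4ccccc4)c(OCc4ccccc4)c3)C(=O)OCc3ccccc3)c2c1)O[C@H](Cc1ccc(OCc2ccccc2)c(OCc2ccccc2)c1)C(=O)OCc1ccccc1 | intermediate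
16 | schizotenuin A | O=C(/C=C/c1cc(O)c2oc(-c3ccc(O)c(O)c3)c(C(=O)O[C@H](Cc3ccc(O)c(O)c3)C(=O)O)c2c1)O[C@H](Cc1ccc(O)c(O)c1)C(=O)O | target

Total step count: 10. Longest linear sequence: 8 steps (steps 1, 2, 3, 4, 6, 7, 9, 10); steps 5 and 8 form the side branch.

Steps least certain to work

Step 6 (key step). The most likely failures are diversion of the excited diazo ketone into a 1,2-hydride shift from C2 (flavone formation), and slow addition of the hindered α-hydroxy ester to the ketene, which leaves time for ketene dimerisation or hydrolysis. Fallback, from 6 back to 12: oxidative ring contraction of 6 with the trivalent iodine reagent PhI(OAc)2 and catalytic H2SO4 in trimethyl orthoformate. This uses the same 1,2-aryl shift but through an iodonium species with no carbene, and should give methyl trans-7-(benzyloxy)-2-[3,4-bis(benzyloxy)phenyl]-5-bromo-2,3-dihydrobenzofuran-3-carboxylate F1. Mild hydrolysis with Me3SnOH in 1,2-dichloroethane would give trans-7-(benzyloxy)-2-[3,4-bis(benzyloxy)phenyl]-5-bromo-2,3-dihydrobenzofuran-3-carboxylic acid F2. Steglich esterification of F2 with 10 (EDC·HCl, DMAP, CH2Cl2) returns to 12.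

Step 4. The lithium enolate of the flavanone may expel the aryloxide by β-elimination (ring opening back to the chalcone) before it is C-acylated, and the crude trifluoroacetyl ketone may be lost on work-up. Fallback, from 6 back to 8: C3 is functionalised on the acid side, where no enolate is formed. Nitrosation with isoamyl nitrite and HCl in THF–EtOH at 0 °C should give 8-(benzyloxy)-2-[3,4-bis(benzyloxy)phenyl]-6-bromo-3-(hydroxyimino)chroman-4-one F3. A Forster reaction of F3 with chloramine generated from aqueous NH3 and NaOCl in THF–aqueous NaOH at 0 °C would then give 8.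

Step 7. The dehydrogenation needs prolonged heating, during which hydride abstraction at the electron-rich benzylic CH2 of the danshensu unit and oxidative loss of benzyl ethers can compete with abstraction at C2. Fallback, from 8 back to 13: the oxidation is moved to a compound that does not yet carry the danshensu unit. Irradiation of 8 at 365 nm with 2-(trimethylsilyl)ethanol in place of 10 should give 2-(trimethylsilyl)ethyl 7-(benzyloxy)-2-[3,4-bis(benzyloxy)phenyl]-5-bromo-2,3-dihydrobenzofuran-3-carboxylate F4. DDQ would convert it into 2-(trimethylsilyl)ethyl 7-(benzyloxy)-2-[3,4-bis(benzyloxy)phenyl]-5-bromobenzofuran-3-carboxylate F5. Bu4NF in THF would free 7-(benzyloxy)-2-[3,4-bis(benzyloxy)phenyl]-5-bromobenzofuran-3-carboxylic acid F6, and Steglich esterification with 10 returns to 13. The price is an acylation with a crowded acid.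

Step 9. Oxidative addition into the bromide para to the furan oxygen may be slow, so that acrylate 14 is consumed by oligomerisation or by amine-induced elimination at its α-acyloxy ester before it couples. Fallback, from 13 back to 15: the C–C bond is made with a robust partner and the ester bond afterwards. A Heck reaction of 13 with acrylic acid (Pd(OAc)2, P(o-tol)3, Et3N, DMF, 90 °C) should give (E)-3-{7-(benzyloxy)-2-[3,4-bis(benzyloxy)phenyl]-3-({(R)-1-(benzyloxy)-3-[3,4-bis(benzyloxy)phenyl]-1-oxopropan-2-yl}oxycarbonyl)benzofuran-5-yl}acrylic acid F7. Esterification of F7 with 10 (EDC·HCl, DMAP) gives 15.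

Step 10. The two benzyl esters may cleave more slowly than the aryl ethers, and on warming the freed catechols may be benzylated or the acyl–oxygen linkages attacked; the polyphenolic triacid can also be lost by oxidation during isolation. Fallback, from 13 and 10 back to 16: the benzyl groups are removed by hydrogenolysis before the alkene exists, and the alkene is made last.
- Palladium-catalysed formylation of 13 (Pd(OAc)2, di(1-adamantyl)-n-butylphosphine, CO/H2, TMEDA, toluene, 100 °C) should give benzyl (R)-3-[3,4-bis(benzyloxy)phenyl]-2-({7-(benzyloxy)-2-[3,4-bis(benzyloxy)phenyl]-5-formylbenzofuran-3-carbonyl}oxy)propanoate F8.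
- Hydrogenolysis (H2, Pd/C, EtOAc–THF, monitored to spare the aldehyde) would give (R)-3-(3,4-dihydroxyphenyl)-2-{[2-(3,4-dihydroxyphenyl)-5-formyl-7-hydroxybenzofuran-3-carbonyl]oxy}propanoic acid F9.
- Separately, 10 is heated with Meldrum's acid in toluene to give 3-({(R)-1-(benzyloxy)-3-[3,4-bis(benzyloxy)phenyl]-1-oxopropan-2-yl}oxy)-3-oxopropanoic acid F10.
- Hydrogenolysis of F10 gives (R)-2-[(carboxyacetyl)oxy]-3-(3,4-dihydroxyphenyl)propanoic acid F11.
- Knoevenagel–Doebner condensation of F9 with F11 (pyridine, catalytic piperidine, 50 °C, N2) should form the E-propenoate with loss of CO2 and arrive at 16.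

Further compounds

F1 | step 6 | methyl trans-7-(benzyloxy)-2-[3,4-bis(benzyloxy)phenyl]-5-bromo-2,3-dihydrobenzofuran-3-carboxylate (racemic; 2R,3R drawn) | Brc1cc(OCc2ccccc2)c2O[C@@H](c3ccc(OCc4ccccc4)c(OCc4ccccc4)c3)[C@H](C(=O)OC)c2c1
F2 | step 6 | trans-7-(benzyloxy)-2-[3,4-bis(benzyloxy)phenyl]-5-bromo-2,3-dihydrobenzofuran-3-carboxylic acid (racemic; 2R,3R drawn) | Brc1cc(OCc2ccccc2)c2O[C@@H](c3ccc(OCc4ccccc4)c(OCc4ccccc4)c3)[C@H](C(=O)O)c2c1
F3 | step 4 | racemic 8-(benzyloxy)-2-[3,4-bis(benzyloxy)phenyl]-6-bromo-3-(hydroxyimino)chroman-4-one | ON=C1C(=O)c2cc(Br)cc(OCc3ccccc3)c2OC1c1ccc(OCc2ccccc2)c(OCc2ccccc2)c1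
F4 | step 7 | 2-(trimethylsilyl)ethyl 7-(benzyloxy)-2-[3,4-bis(benzyloxy)phenyl]-5-bromo-2,3-dihydrobenzofuran-3-carboxylate (racemic cis/trans mixture) | C[Si](C)(C)CCOC(=O)C1C(c2ccc(OCc3ccccc3)c(OCc3ccccc3)c2)Oc2c(OCc3ccccc3)cc(Br)cc21
F5 | step 7 | 2-(trimethylsilyl)ethyl 7-(benzyloxy)-2-[3,4-bis(benzyloxy)phenyl]-5-bromobenzofuran-3-carboxylate | C[Si](C)(C)CCOC(=O)c1c(-c2ccc(OCc3ccccc3)c(OCc3ccccc3)c2)oc2c(OCc3ccccc3)cc(Br)cc12
F6 | step 7 | 7-(benzyloxy)-2-[3,4-bis(benzyloxy)phenyl]-5-bromobenzofuran-3-carboxylic acid | OC(=O)c1c(-c2ccc(OCc3ccccc3)c(OCc3ccccc3)c2)oc2c(OCc3ccccc3)cc(Br)cc12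
F7 | step 9 | (E)-3-{7-(benzyloxy)-2-[3,4-bis(benzyloxy)phenyl]-3-({(R)-1-(benzyloxy)-3-[3,4-bis(benzyloxy)phenyl]-1-oxopropan-2-yl}oxycarbonyl)benzofuran-5-yl}acrylic acid | OC(=O)/C=C/c1cc(OCc2ccccc2)c2oc(-c3ccc(OCc4ccccc4)c(OCc4ccccc4)c3)c(C(=O)O[C@H](Cc3ccc(OCc4ccccc4)c(OCc4ccccc4)c3)C(=O)OCc3ccccc3)c2c1
F8 | step 10 | benzyl (R)-3-[3,4-bis(benzyloxy)phenyl]-2-({7-(benzyloxy)-2-[3,4-bis(benzyloxy)phenyl]-5-formylbenzofuran-3-carbonyl}oxy)propanoate | O=Cc1cc(OCc2ccccc2)c2oc(-c3ccc(OCc4ccccc4)c(OCc4ccccc4)c3)c(C(=O)O[C@H](Cc3ccc(OCc4ccccc4)c(OCc4ccccc4)c3)C(=O)OCc3ccccc3)c2c1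
F9 | step 10 | (R)-3-(3,4-dihydroxyphenyl)-2-{[2-(3,4-dihydroxyphenyl)-5-formyl-7-hydroxybenzofuran-3-carbonyl]oxy}propanoic acid | O=Cc1cc(O)c2oc(-c3ccc(O)c(O)c3)c(C(=O)O[C@H](Cc3ccc(O)c(O)c3)C(=O)O)c2c1
F10 | step 10 | 3-({(R)-1-(benzyloxy)-3-[3,4-bis(benzyloxy)phenyl]-1-oxopropan-2-yl}oxy)-3-oxopropanoic acid | OC(=O)CC(=O)O[C@H](Cc1ccc(OCc2ccccc2)c(OCc2ccccc2)c1)C(=O)OCc1ccccc1
F11 | step 10 | (R)-2-[(carboxyacetyl)oxy]-3-(3,4-dihydroxyphenyl)propanoic acid | OC(=O)CC(=O)O[C@H](Cc1ccc(O)c(O)c1)C(=O)O
A1 | alternative 1 | benzyl (R)-3-[3,4-bis(benzyloxy)phenyl]-2-({2-[3,4-bis(benzyloxy)phenyl]-4-(2-diazoacetyl)furan-3-carbonyl}oxy)propanoate | [N-]=[N+]=CC(=O)c1coc(-c2ccc(OCc3ccccc3)c(OCc3ccccc3)c2)c1C(=O)O[C@H](Cc1ccc(OCc2ccccc2)c(OCc2ccccc2)c1)C(=O)OCc1ccccc1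
A2 | alternative 1 | (triisopropylsilyloxy)ethyne | C#CO[Si](C(C)C)(C(C)C)C(C)C
A3 | alternative 1 | benzyl (R)-3-[3,4-bis(benzyloxy)phenyl]-2-({2-[3,4-bis(benzyloxy)phenyl]-7-hydroxy-5-(triisopropylsilyloxy)benzofuran-3-carbonyl}oxy)propanoate | Oc1cc(O[Si](C(C)C)(C(C)C)C(C)C)cc2c(C(=O)O[C@H](Cc3ccc(OCc4ccccc4)c(OCc4ccccc4)c3)C(=O)OCc3ccccc3)c(-c3ccc(OCc4ccccc4)c(OCc4ccccc4)c3)oc12
A4 | alternative 2 | benzyl (R)-2-{[(E)-3-(3-benzyloxy-4-hydroxyphenyl)acryloyl]oxy}-3-[3,4-bis(benzyloxy)phenyl]propanoate | O=C(/C=C/c1ccc(O)c(OCc2ccccc2)c1)O[C@H](Cc1ccc(OCc2ccccc2)c(OCc2ccccc2)c1)C(=O)OCc1ccccc1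
A5 | alternative 2 | octabenzyl trans-2,3-dihydroschizotenuin A with the 4-hydroxyl of the 2-aryl ring free (2R,3R diastereomer drawn) | O=C(/C=C/c1cc(OCc2ccccc2)c2O[C@@H](c3ccc(O)c(OCc4ccccc4)c3)[C@H](C(=O)O[C@H](Cc3ccc(OCc4ccccc4)c(OCc4ccccc4)c3)C(=O)OCc3ccccc3)c2c1)O[C@H](Cc1ccc(OCc2ccccc2)c(OCc2ccccc2)c1)C(=O)OCc1ccccc1
A6 | alternative 3 | benzyl (R)-2-{[(E)-3-(3-benzyloxy-5-{[3,4-bis(benzyloxy)phenyl]ethynyl}-4-hydroxyphenyl)acryloyl]oxy}-3-[3,4-bis(benzyloxy)phenyl]propanoate | O=C(/C=C/c1cc(OCc2ccccc2)c(O)c(C#Cc2ccc(OCc3ccccc3)c(OCc3ccccc3)c2)c1)O[C@H](Cc1ccc(OCc2ccccc2)c(OCc2ccccc2)c1)C(=O)OCc1ccccc1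
A7 | alternative 3 | carbon monoxide | [C-]#[O+]
A8 | alternative 3 | nonabenzyl schizotenuin A (identical with 15) | O=C(/C=C/c1cc(OCc2ccccc2)c2oc(-c3ccc(OCc4ccccc4)c(OCc4ccccc4)c3)c(C(=O)O[C@H](Cc3ccc(OCc4ccccc4)c(OCc4ccccc4)c3)C(=O)OCc3ccccc3)c2c1)O[C@H](Cc1ccc(OCc2ccccc2)c(OCc2ccccc2)c1)C(=O)OCc1ccccc1
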